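## Retrosynthetic overview

1. The target is methyl (−)-shikimate (3R,4S,5R) carrying the same (E)-3-methylpent-2-enoyl group on O3 and O5, with O4 free. No C–C bond has to be made.
2. Key disconnections are C5–O (SN2 opening of a 4,5-epoxide by the carboxylate) and O3–C(acyl) (acyl transfer). Both come from one molecule of the symmetric enoic anhydride in one flask.
3. O4 is stored as the oxirane oxygen, so it never meets an acyl donor. C5 is inverted twice (epoxide closure, epoxide opening), which gives net retention.
4. The epoxy alcohol comes from methyl shikimate by Mitsunobu cyclodehydration, and methyl shikimate comes from (−)-shikimic acid by Fischer esterification.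
5. Ring order: the cyclohexene ring is bought with shikimic acid. The only ring formed is the oxirane (second step), and it is opened again in the last step.

Assumption: (E)-3-methylpent-2-enoic acid is bought geometrically pure as a catalogue compound, so both E double bonds come with the starting material.

## Route

Step 1
Reactants: 1 (−)-shikimic acid [(3R,4S,5R)-3,4,5-trihydroxycyclohex-1-ene-1-carboxylic acid]
Product: 2 methyl (−)-shikimate [methyl (3R,4S,5R)-3,4,5-trihydroxycyclohex-1-ene-1-carboxylate]
Conditions: MeOH, Amberlyst 15 (H+ form, cat.), reflux, 16 h
Reagents that add atoms: methanol, CO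
Why: Fischer esterification in a large excess of methanol drives the equilibrium to the ester, and no stereocentre or hydroxyl group is touched.

Step 2
Reactants: 2 methyl (−)-shikimate
Product: 3 methyl (3R,4R,5S)-4,5-epoxy-3-hydroxycyclohex-1-ene-1-carboxylate [methyl (1S,5R,6R)-5-hydroxy-7-oxabicyclo[4.1.0]hept-3-ene-3-carboxylate; oxirane oxygen cis to the 3-OH]
Conditions: PPh3 (1.2 equiv), DIAD (1.2 equiv), THF, 0 °C to rt, 2 h
Reagents that add atoms: none
Why: In this Mitsunobu cyclodehydration, known for this very triol, the least hindered 5-OH becomes the oxyphosphonium leaving group and the trans 4-oxygen displaces it by intramolecular SN2, so C5 is inverted (R to S) while C3 and C4 keep their geometry (the C4 descriptor changes from S to R only through the priority rules).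

Step 3
Reactants: 3 methyl (3R,4R,5S)-4,5-epoxy-3-hydroxycyclohex-1-ene-1-carboxylate; 4 (E)-3-methylpent-2-enoic acid (2.1 equiv)
Product: 7 methyl (3R,4S,5R)-4-hydroxy-3,5-bis[(E)-3-methylpent-2-enoyloxy]cyclohex-1-ene-1-carboxylate (target), via enoic anhydride 5 (not isolated), via 3-acyloxy epoxide 6 (not isolated)
Conditions: 4 (2.1 equiv), iPrN=C=NiPr (1.0 equiv), CH2Cl2 (0.5 M), 0 °C, 30 min; then 3, DMAP (10 mol%), [N,N'-bis(3,5-di-tert-butylsalicylidene)ethane-1,2-diaminato]cobalt (C32H46CoN2O2, divalent cobalt, 5 mol%, pre-stirred with a little 4 in air to give the trivalent cobalt carboxylate), 0 °C, 2 h, then 30 °C, 36 h; pH 7 work-up, amine-free silica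
Reagents that add atoms: (E)-3-methylpent-2-enoic acid 4, CC/C(C)=C/C(=O)O (supplies both acyloxy groups)
Why: Proposed new method: anhydride-splitting relay diacyloxylation of a cis-epoxy alcohol under one binary catalyst, in which DMAP passes the acyl half of 5 to O3, the only free hydroxyl (retention, gives 6), this acylation releases exactly one equivalent of 4, and the trivalent cobalt salen carboxylate pair (one cobalt binds the oxirane, a second delivers carboxylate) then adds it by SN2 attack at C5 anti to the oxirane oxygen, so that C5 is inverted a second time (S back to R), O4 appears as the only hydroxyl when no acyl donor is left, and C4 is avoided because the neighbouring 3-acyloxy group deactivates it inductively and, being cis to the oxirane, cannot participate, just as azide is known to choose the same carbon in this epoxide type; the closest known reaction types are Steglich/DMAP acyl transfer, cobalt-salen-catalysed addition of carboxylic acids to cyclohexene oxides and the alternating elementary steps of epoxide/anhydride ring-opening copolymerisation, none of which has been used to split one acyclic anhydride over an epoxy alcohol.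

## Compound list

1 | (−)-shikimic acid, (3R,4S,5R)-3,4,5-trihydroxycyclohex-1-ene-1-carboxylic acid | O[C@@H]1C=C(C(=O)O)C[C@@H](O)[C@@H]1O | starting material
2 | methyl (−)-shikimate, methyl (3R,4S,5R)-3,4,5-trihydroxycyclohex-1-ene-1-carboxylate | O[C@@H]1C=C(C(=O)OC)C[C@@H](O)[C@@H]1O | intermediate
3 | methyl (3R,4R,5S)-4,5-epoxy-3-hydroxycyclohex-1-ene-1-carboxylate (oxirane cis to 3-OH) | O[C@@H]1C=C(C(=O)OC)C[C@@H]2O[C@H]12 | intermediate
4 | (E)-3-methylpent-2-enoic acid | CC/C(C)=C/C(=O)O | starting material
5 | (E)-3-methylpent-2-enoic anhydride (both double bonds E) | CC/C(C)=C/C(=O)OC(=O)/C=C(\C)CC | intermediate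
6 | methyl (3R,4S,5S)-4,5-epoxy-3-[(E)-3-methylpent-2-enoyloxy]cyclohex-1-ene-1-carboxylate (oxirane cis to the 3-acyloxy group) | CC/C(C)=C/C(=O)O[C@@H]1C=C(C(=O)OC)C[C@@H]2O[C@H]12 | intermediate
7 | methyl (3R,4S,5R)-4-hydroxy-3,5-bis[(E)-3-methylpent-2-enoyloxy]cyclohex-1-ene-1-carboxylate | CC/C(C)=C/C(=O)O[C@@H]1C=C(C(=O)OC)C[C@@H](OC(=O)/C=C(\C)CC)[C@@H]1O | target

## Step count and risks

Total step count: 3. Longest linear sequence: 3 (1 to 2 to 3 to 7).

**Risk A, the third step (the proposed new step).**
- The oxirane may open before all anhydride is spent, which would acylate O4.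
- The carboxylate addition may be slow, or may partly attack C4.
- The 3-acyl group may migrate to the cis 4-OH.
- DMAP may deconjugate the enoyl group or scramble its E geometry.

The fallback uses known chemistry only. It sets out from 3 and comes back at 7. An ordinary Steglich esterification of 3 with 1.1 equiv of 4 (diisopropylcarbodiimide, DMAP cat., CH2Cl2, 0 °C), followed by chromatography, gives 6 as an isolated compound. Separately, 4 is neutralised with Cs2CO3 in MeOH and dried to caesium (E)-3-methylpent-2-enoate F1. Pure 6 is then opened by stoichiometric F1 (1.5 equiv), buffered with free 4 (1.5 equiv), in DMF at 60 °C. This is a classical SN2 opening of an epoxide by a carboxylate salt at C5, and it gives 7.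

**Risk B, the second step.**
- The allylic 3-OH may be activated in competition, leading to elimination and aromatisation.
- Compound 3 may be hard to free from the hydrazine dicarboxylate.

The fallback replaces redox dehydration by a sulfonate displacement. It sets out from 2 and comes back at 3.
- 2,2-Dimethoxypropane and cat. camphorsulfonic acid in acetone give methyl 3,4-O-isopropylideneshikimate F2.
- MsCl and Et3N in CH2Cl2 at 0 °C give methyl 3,4-O-isopropylidene-5-O-methanesulfonylshikimate F3.
- 80% aqueous AcOH at 45 °C removes the acetonide to give methyl 5-O-methanesulfonylshikimate F4.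
- KHCO3 in aqueous MeOH at 55 °C lets the 4-oxygen displace the mesylate with inversion, giving 3.

**Risk C, the first step.**
- Conversion may be incomplete.
- Acid may promote dehydration to aromatic by-products on long reflux.

The fallback changes from acid-catalysed acyl substitution to O-alkylation of the carboxylate. It sets out from 1 and comes back at 2. Compound 1 is stirred with KHCO3 (1.2 equiv) and MeI (1.5 equiv) in DMF at rt, an SN2 reaction at the methyl carbon that leaves the hydroxyl groups untouched. It makes no compound outside the list (entry F0).

## Further compounds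

F1 | step 3 | caesium (E)-3-methylpent-2-enoate | CC/C(C)=C/C(=O)[O-].[Cs+]
F2 | step 2 | methyl 3,4-O-isopropylideneshikimate (configuration of 2 at C3, C4, C5) | CC1(C)O[C@@H]2C=C(C(=O)OC)C[C@@H](O)[C@@H]2O1
F3 | step 2 | methyl 3,4-O-isopropylidene-5-O-methanesulfonylshikimate | CC1(C)O[C@@H]2C=C(C(=O)OC)C[C@@H](OS(C)(=O)=O)[C@@H]2O1
F4 | step 2 | methyl 5-O-methanesulfonylshikimate | O[C@@H]1C=C(C(=O)OC)C[C@@H](OS(C)(=O)=O)[C@@H]1O
F0 | step 1 | none | none
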